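**Strategy.** The C4a–C8a ring-fusion bond (hexahydronaphthalene numbering of the target) is treated as the tail-to-tail bond between the β-carbons of two acrylate units (C4–C4a and C1–C8a) that flank the C2=C3 alkene of ring A. One nickel-catalysed [2+2+2] cycloaddition of an acyclic bis-enoate with octadec-1-yne forms this bond, closes ring A together with a temporary δ-lactone, and sets C1, C4, C4a and C8a. The precursor is the mixed maleate/(E)-enoate diester of an enantioenriched homoallylic carbinol; its stereocentre steers the cyclisation and later becomes the C7 ketone. Lactone opening, oxidation, C-acylation and Knoevenagel closure then build ring B.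

Key step: step 4

Remark on numbering: C1–C8a always mean the target positions (C1 and C4 carry CO2Me, C2 and C7 carry hexadecyl, C5 is the ketone, C6 carries CO2Me).

Assumption: the (S)-carbinol of 3 is taken to relay to the required ring-fusion configuration through an equatorial hexadecyl group in the chair-like cyclisation. Because this centre is later oxidised to the C7 ketone, the antipodal ligand in step 1 corrects the sense if the relay proves opposite.

Step 1
Reactants: 1 heptadecan-1-ol; 2 allyl acetate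
Product: 3 (4S)-icos-1-en-4-ol
Conditions: [Ir(cod)Cl]2 (2.5 mol%), BINAP antipode that gives the (S)-carbinol (5 mol%), 4-chloro-3-nitrobenzoic acid (10 mol%), Cs2CO3 (20 mol%), THF, 100 °C
Reagents that add atoms: none
Why: Iridium-catalysed transfer-hydrogenative carbonyl allylation: the catalyst dehydrogenates the alcohol to the aldehyde and delivers a chiral π-allyliridium to one aldehyde face, so the carbinol centre is set by the BINAP ligand.

Step 2
Reactants: 3 (4S)-icos-1-en-4-ol; 4 methyl acrylate
Product: 5 methyl (2E,5S)-5-hydroxyhenicos-2-enoate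
Conditions: second-generation Grubbs catalyst (3 mol%), methyl acrylate (3 equiv), CH2Cl2, 40 °C
Reagents that add atoms: none
Why: Olefin cross-metathesis of a terminal alkene with an acrylate is selective for the cross product and should give the (E)-enoate without touching the carbinol centre.

Step 3
Reactants: 5 methyl (2E,5S)-5-hydroxyhenicos-2-enoate; 6 maleic anhydride
Product: 8 methyl (2E,5S)-5-{[(2Z)-4-methoxy-4-oxobut-2-enoyl]oxy}henicos-2-enoate, via maleate half-ester acid 7 (not isolated)
Conditions: maleic anhydride (1.5 equiv), DMAP (10 mol%), CH2Cl2, 25 °C; then TMSCHN2, toluene/MeOH, 0 °C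
Reagents that add atoms: trimethylsilyldiazomethane C[Si](C)(C)C=[N+]=[N-]
Why: DMAP-catalysed ring opening of the cyclic anhydride by the secondary alcohol keeps the (Z)-alkene, and diazoalkane O-methylation of the freed acid is neutral, so neither the maleate geometry nor the carbinol centre should be disturbed.

Step 4
Reactants: 8 methyl (2E,5S)-5-{[(2Z)-4-methoxy-4-oxobut-2-enoyl]oxy}henicos-2-enoate; 9 octadec-1-yne
Product: 10 dimethyl (3S)-3,6-dihexadecyl-1-oxo-3,4,4a,5,8,8a-hexahydro-1H-isochromene-5,8-dicarboxylate (cis-fused δ-lactone; H-3 cis to H-4a; H-4a, H-8a and H-8 mutually cis; H-5 trans to H-4a)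
Conditions: Ni(cod)2 (10 mol%), 1,3-bis(2,6-diisopropylphenyl)imidazol-2-ylidene (10 mol%), toluene, 60 °C, 9 (1.5 equiv) added over 6 h
Reagents that add atoms: none
Why: Proposed new method: zerovalent nickel should bind both electron-poor alkenes of 8 and couple them tail to tail (C4a–C8a) to a bis(ester-stabilised) nickelacyclopentane, into which the alkyne inserts before C–C reductive elimination closes the cyclohexene; the closest known reactions are the zerovalent-nickel-catalysed [2+2+2] cycloaddition of two enones with an alkyne and the tail-to-tail oxidative coupling of acrylates on zerovalent nickel. The δ-lactone closes in the oxidative coupling as a six-membered ring through a chair-like arrangement of the homoallylic ester tether (which offers no allylic C–O bond to nickel), and ring A closes as the six-membered ring of the cycloaddition when the alkyne carbons bond to C1 and C4. The carbinol stereocentre, with its hexadecyl chain equatorial in that chair, selects the face of the (E)-enoate and so fixes C8a, and because both alkenes sit on one nickel atom the new bond is made syn, which gives the cis ring fusion at C4a. Suprafacial, stereoretentive engagement of each alkene should carry the (E)-geometry into the trans relation of the C1 ester to C8 and the (Z)-maleate geometry into the cis relation of the C4 ester to the lactone carbonyl. The step needs cross-selectivity over alkyne oligomerisation, which slow addition of 9 to the chelating bis-enoate should secure. It also needs the orientation that puts hexadecyl next to C1, expected because the bulky carbene steers the alkyl-bearing alkyne carbon into the first C–C bond at the less encumbered, non-chelated Ni–C1 bond, leaving the lactone-carbonyl-chelated Ni–C4 bond to eliminate with the CH terminus.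

Step 5
Reactants: 10 dimethyl (3S)-3,6-dihexadecyl-1-oxo-3,4,4a,5,8,8a-hexahydro-1H-isochromene-5,8-dicarboxylate
Product: 12 4-hexadecyl-2,5-bis(methoxycarbonyl)-6-(2-oxooctadecyl)cyclohex-3-ene-1-carboxylic acid (H-1, H-2 and H-6 cis; H-5 trans to H-6), via hydroxy acid 11 (not isolated)
Conditions: LiOH·H2O (1.05 equiv), THF/H2O, 0 °C; 1 M HCl to pH 4, extraction; then Dess–Martin periodinane, CH2Cl2, 0 °C to 25 °C
Reagents that add atoms: lithium hydroxide [Li+].[OH-]
Why: A δ-lactone should be saponified far faster than the two α-branched methyl esters, and Dess–Martin oxidation turns the freed secondary carbinol (the temporary stereocentre) into the C7 ketone before it can relactonise, with no ring stereocentre involved.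

Step 6
Reactants: 12 4-hexadecyl-2,5-bis(methoxycarbonyl)-6-(2-oxooctadecyl)cyclohex-3-ene-1-carboxylic acid; 13 potassium methyl malonate
Product: 16 dimethyl 2-hexadecyl-5-(3-methoxy-3-oxopropanoyl)-6-(2-oxooctadecyl)cyclohex-2-ene-1,4-dicarboxylate (H-4, H-5 and H-6 cis; H-1 trans to H-6), via acyl imidazolide 14 (not isolated), via acylmalonate half-ester 15 (not isolated)
Conditions: CDI, THF, 25 °C; then 13, MgCl2, Et3N, MeCN, 25 °C; 1 M HCl work-up
Reagents that add atoms: none
Why: Magnesium-malonate C-acylation of the acyl imidazolide followed by decarboxylation (Masamune-type Claisen homologation) is a weakly basic route to the β-keto ester and should leave the α-stereocentre of the acid and the 1,5-related ketone untouched.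

Step 7
Reactants: 16 dimethyl 2-hexadecyl-5-(3-methoxy-3-oxopropanoyl)-6-(2-oxooctadecyl)cyclohex-2-ene-1,4-dicarboxylate
Product: 18 trimethyl (1S,4R,4aS,8aR)-2,7-dihexadecyl-5-oxo-1,4,4a,5,8,8a-hexahydronaphthalene-1,4,6-tricarboxylate, via aldol adduct 17 (not isolated)
Conditions: piperidine (20 mol%), AcOH (20 mol%), 4 Å molecular sieves, toluene, 50 °C
Reagents that add atoms: none
Why: Intramolecular Knoevenagel condensation: the doubly activated C6 methylene adds to the C7 ketone in a 6-(enolexo)-exo-trig aldol and loses water to the tetrasubstituted enone of ring B, and buffered amine catalysis should leave C4a and the β,γ-unsaturated esters unchanged.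

**Compound list**

1 | heptadecan-1-ol | CCCCCCCCCCCCCCCCCO | starting material
2 | allyl acetate | CC(=O)OCC=C | starting material
3 | (4S)-icos-1-en-4-ol | C=CC[C@@H](O)CCCCCCCCCCCCCCCC | intermediate
4 | methyl acrylate | C=CC(=O)OC | starting material
5 | methyl (2E,5S)-5-hydroxyhenicos-2-enoate | COC(=O)/C=C/C[C@@H](O)CCCCCCCCCCCCCCCC | intermediate
6 | maleic anhydride | O=C1C=CC(=O)O1 | starting material
7 | (2Z)-4-{[(2E,5S)-1-methoxy-1-oxohenicos-2-en-5-yl]oxy}-4-oxobut-2-enoic acid | OC(=O)/C=C\C(=O)O[C@@H](CCCCCCCCCCCCCCCC)C/C=C/C(=O)OC | intermediate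
8 | methyl (2E,5S)-5-{[(2Z)-4-methoxy-4-oxobut-2-enoyl]oxy}henicos-2-enoate | COC(=O)/C=C\C(=O)O[C@@H](CCCCCCCCCCCCCCCC)C/C=C/C(=O)OC | intermediate
9 | octadec-1-yne | CCCCCCCCCCCCCCCCC#C | starting material
10 | dimethyl (3S)-3,6-dihexadecyl-1-oxo-3,4,4a,5,8,8a-hexahydro-1H-isochromene-5,8-dicarboxylate (cis-fused; H-3 cis to H-4a; H-4a, H-8a, H-8 cis; H-5 trans to H-4a) | CCCCCCCCCCCCCCCCC1=C[C@@H](C(=O)OC)[C@H]2C(=O)O[C@@H](CCCCCCCCCCCCCCCC)C[C@H]2[C@@H]1C(=O)OC | intermediate
11 | 4-hexadecyl-6-[(2S)-2-hydroxyoctadecyl]-2,5-bis(methoxycarbonyl)cyclohex-3-ene-1-carboxylic acid (H-1, H-2, H-6 cis; H-5 trans to H-6) | CCCCCCCCCCCCCCCCC1=C[C@@H](C(=O)OC)[C@@H](C(=O)O)[C@@H](C[C@@H](O)CCCCCCCCCCCCCCCC)[C@@H]1C(=O)OC | intermediate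
12 | 4-hexadecyl-2,5-bis(methoxycarbonyl)-6-(2-oxooctadecyl)cyclohex-3-ene-1-carboxylic acid (H-1, H-2, H-6 cis; H-5 trans to H-6) | CCCCCCCCCCCCCCCCC1=C[C@@H](C(=O)OC)[C@@H](C(=O)O)[C@@H](CC(=O)CCCCCCCCCCCCCCCC)[C@@H]1C(=O)OC | intermediate
13 | potassium methyl malonate (potassium 3-methoxy-3-oxopropanoate) | COC(=O)CC(=O)[O-].[K+] | starting material
14 | acyl imidazolide of 12 (dimethyl 2-hexadecyl-5-(imidazole-1-carbonyl)-6-(2-oxooctadecyl)cyclohex-2-ene-1,4-dicarboxylate) | CCCCCCCCCCCCCCCCC1=C[C@@H](C(=O)OC)[C@@H](C(=O)n2ccnc2)[C@@H](CC(=O)CCCCCCCCCCCCCCCC)[C@@H]1C(=O)OC | intermediate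
15 | 2-acylmalonic acid monomethyl ester derived from 14 (malonate carbon unassigned) | CCCCCCCCCCCCCCCCC1=C[C@@H](C(=O)OC)[C@@H](C(=O)C(C(=O)O)C(=O)OC)[C@@H](CC(=O)CCCCCCCCCCCCCCCC)[C@@H]1C(=O)OC | intermediate
16 | dimethyl 2-hexadecyl-5-(3-methoxy-3-oxopropanoyl)-6-(2-oxooctadecyl)cyclohex-2-ene-1,4-dicarboxylate (H-4, H-5, H-6 cis; H-1 trans to H-6) | CCCCCCCCCCCCCCCCC1=C[C@@H](C(=O)OC)[C@@H](C(=O)CC(=O)OC)[C@@H](CC(=O)CCCCCCCCCCCCCCCC)[C@@H]1C(=O)OC | intermediate
17 | trimethyl 2,7-dihexadecyl-7-hydroxy-5-oxo-1,4,4a,5,6,7,8,8a-octahydronaphthalene-1,4,6-tricarboxylate (C6 and C7 unassigned) | CCCCCCCCCCCCCCCCC1=C[C@@H](C(=O)OC)[C@H]2C(=O)C(C(=O)OC)C(O)(CCCCCCCCCCCCCCCC)C[C@H]2[C@@H]1C(=O)OC | intermediate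
18 | trimethyl (1S,4R,4aS,8aR)-2,7-dihexadecyl-5-oxo-1,4,4a,5,8,8a-hexahydronaphthalene-1,4,6-tricarboxylate | CCCCCCCCCCCCCCCCC1=C[C@@H](C(=O)OC)[C@H]2C(=O)C(C(=O)OC)=C(CCCCCCCCCCCCCCCC)C[C@H]2[C@@H]1C(=O)OC | target

Total step count: 7. Longest linear sequence: 7 steps (steps 1 to 7 from heptadecan-1-ol).

**Steps most likely to fail**

1. Step 4 (proposed new method). The nickel may oligomerise the alkyne instead of engaging the bis-enoate. The alkyne may insert with the opposite orientation, which would put hexadecyl next to C4. The maleate may isomerise on nickel before C–C coupling, which would invert C4. The carbinol may relay poorly, or the fusion may come out trans. Fallback with known chemistry only, setting out from 5 and 9 and returning at 10, in which the C4a–C8a bond is still made in a ring closure: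
   - Bromine addition to 5 gives methyl (5S)-2,3-dibromo-5-hydroxyhenicosanoate F1, and triethylamine eliminates HBr to methyl (2Z,5S)-2-bromo-5-hydroxyhenicos-2-enoate F2.
   - Copper-catalysed Markovnikov protoboration of 9 (CuCl, a carbene ligand, NaOtBu, B2pin2, MeOH) gives 4,4,5,5-tetramethyl-2-(octadec-1-en-2-yl)-1,3,2-dioxaborolane F3.
   - Suzuki coupling of F2 with F3 (Pd(dppf)Cl2, K3PO4, THF/H2O) gives methyl (2E,5S)-5-hydroxy-2-(octadec-1-en-2-yl)henicos-2-enoate F4.
   - Separately, the dienolate of methyl but-3-enoate (LDA) is alkylated at its α-carbon with tert-butyl bromoacetate to 4-tert-butyl 1-methyl 2-ethenylbutanedioate F5, and CF3CO2H gives 3-(methoxycarbonyl)pent-4-enoic acid F6.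
   - Carbodiimide esterification of F4 with F6 (diisopropylcarbodiimide, DMAP) gives (2E,5S)-1-methoxy-2-(octadec-1-en-2-yl)-1-oxohenicos-2-en-5-yl methyl 2-ethenylbutanedioate F7.
   - KHMDS (THF, −78 °C, then AcOH) should deprotonate the less hindered CH2 and close the δ-lactone by 6-exo-trig Michael addition, with α-protonation of the resulting dienolate, to methyl 2-[6-hexadecyl-3-(1-methoxy-1-oxobut-3-en-2-yl)-2-oxooxan-4-yl]-3-methylidenenonadecanoate F8, whose diastereomers would be separated.
   - Ring-closing metathesis of F8 (second-generation Hoveyda–Grubbs catalyst, toluene, 80 °C) closes ring A with the alkene at C2=C3 and returns to 10.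

2. Step 5. Hydroxide may epimerise C4a or C4, or move the C2=C3 alkene into conjugation, and the free δ-hydroxy acid may relactonise before it is oxidised. Fallback, setting out from 10 and returning at 16: the lithium enolate of methyl acetate (LDA, methyl acetate, THF, −78 °C) opens the lactone by Claisen-type acyl substitution to dimethyl 2-hexadecyl-6-[(2S)-2-hydroxyoctadecyl]-5-(3-methoxy-3-oxopropanoyl)cyclohex-2-ene-1,4-dicarboxylate F9 (in equilibrium with its cyclic hemiketal). Dess–Martin oxidation of F9 then gives 16 directly, so no free hydroxy acid is formed and the separate C-acylation is not needed.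

3. Step 7. The amine may epimerise C4a through the enol of the C5 ketone, the ring-A alkene may migrate into conjugation, or the aldol adduct may revert instead of dehydrating. Fallback, setting out from 12 (through 14) and returning at 18: the acyl imidazolide 14 acylates the magnesium enolate of trimethyl phosphonoacetate (MgCl2, Et3N, MeCN) to dimethyl 5-[2-(dimethoxyphosphoryl)-3-methoxy-3-oxopropanoyl]-2-hexadecyl-6-(2-oxooctadecyl)cyclohex-2-ene-1,4-dicarboxylate F10. An intramolecular Horner–Wadsworth–Emmons olefination of the C7 ketone (LiCl, DBU, MeCN, 25 °C) then forms the C6=C7 bond irreversibly and gives 18.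

Further compounds
F1 | step 4 | methyl (5S)-2,3-dibromo-5-hydroxyhenicosanoate | COC(=O)C(Br)C(Br)C[C@@H](O)CCCCCCCCCCCCCCCC
F2 | step 4 | methyl (2Z,5S)-2-bromo-5-hydroxyhenicos-2-enoate | COC(=O)/C(Br)=C/C[C@@H](O)CCCCCCCCCCCCCCCC
F3 | step 4 | 4,4,5,5-tetramethyl-2-(octadec-1-en-2-yl)-1,3,2-dioxaborolane | C=C(CCCCCCCCCCCCCCCC)B1OC(C)(C)C(C)(C)O1
F4 | step 4 | methyl (2E,5S)-5-hydroxy-2-(octadec-1-en-2-yl)henicos-2-enoate | COC(=O)/C(C(=C)CCCCCCCCCCCCCCCC)=C/C[C@@H](O)CCCCCCCCCCCCCCCC
F5 | step 4 | 4-tert-butyl 1-methyl 2-ethenylbutanedioate | COC(=O)C(C=C)CC(=O)OC(C)(C)C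
F6 | step 4 | 3-(methoxycarbonyl)pent-4-enoic acid | COC(=O)C(C=C)CC(=O)O
F7 | step 4 | (2E,5S)-1-methoxy-2-(octadec-1-en-2-yl)-1-oxohenicos-2-en-5-yl methyl 2-ethenylbutanedioate | COC(=O)C(C=C)CC(=O)O[C@@H](CCCCCCCCCCCCCCCC)C/C=C(\C(=C)CCCCCCCCCCCCCCCC)C(=O)OC
F8 | step 4 | methyl 2-[6-hexadecyl-3-(1-methoxy-1-oxobut-3-en-2-yl)-2-oxooxan-4-yl]-3-methylidenenonadecanoate | C=C(CCCCCCCCCCCCCCCC)[C@@H](C(=O)OC)[C@@H]1C[C@H](CCCCCCCCCCCCCCCC)OC(=O)[C@@H]1[C@@H](C=C)C(=O)OC
F9 | step 5 | dimethyl 2-hexadecyl-6-[(2S)-2-hydroxyoctadecyl]-5-(3-methoxy-3-oxopropanoyl)cyclohex-2-ene-1,4-dicarboxylate | CCCCCCCCCCCCCCCCC1=C[C@@H](C(=O)OC)[C@@H](C(=O)CC(=O)OC)[C@@H](C[C@@H](O)CCCCCCCCCCCCCCCC)[C@@H]1C(=O)OC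
F10 | step 7 | dimethyl 5-[2-(dimethoxyphosphoryl)-3-methoxy-3-oxopropanoyl]-2-hexadecyl-6-(2-oxooctadecyl)cyclohex-2-ene-1,4-dicarboxylate | CCCCCCCCCCCCCCCCC1=C[C@@H](C(=O)OC)[C@@H](C(=O)C(C(=O)OC)P(=O)(OC)OC)[C@@H](CC(=O)CCCCCCCCCCCCCCCC)[C@@H]1C(=O)OC
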